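**Retrosynthetic overview**
1. Target ⇐ its 5,7,4'-tri-O-benzyl ether by final hydrogenolysis. The isoflavone core (rings A, C and B) is bought intact as genistein, so no ring of the target is built.
2. Key disconnection C8–C1'' (aryl–CH2): a visible-light iridium/nickel decarboxylative coupling of 8-iodo-tri-O-benzylgenistein with the carboxylate from hydroxide opening of (4S)-4-hydroxy-5,5-dimethyloxolan-2-one.
3. Aryl iodide ⇐ genistein by exhaustive O-benzylation, then C8-selective iodination (C6 is shielded between two benzyloxy groups).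
4. Lactone ⇐ the acetonide of (S)-malic acid. MeMgBr turns the dioxolanone carbonyl into the CMe2OH carbon, the other carboxyl carbon is later lost as CO2, and the stereocentre is carried through untouched.
5. Ring order: the only ring made is the transient γ-lactone (step 1), which is opened again in step 4.

Assumption: the side-chain stereocentre in the SMILES is read as (2S), and compound 1 is bought as the catalogue (S)-enantiomer, the acetonide of natural (S)-malic acid. The priority order OH > CMe2OH/CO2R > CH2 is the same in 1 and in the target, so (S) is carried through as (S).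

**Route**

Step 1
Reactants: 1 2-[(4S)-2,2-dimethyl-5-oxo-1,3-dioxolan-4-yl]acetic acid
Product: 3 (4S)-4-hydroxy-5,5-dimethyloxolan-2-one, via (3S)-3,4-dihydroxy-4-methylpentanoic acid 2 (not isolated)
Conditions: MeMgBr (4.5 equiv), THF, −20 °C → rt, 4 h; then 2 N HCl to pH 1, rt, 2 h; continuous EtOAc extraction
Reagents that add atoms: methylmagnesium bromide, C[Mg]Br
Why: Grignard double addition to the activated dioxolanone carbonyl (the acid protects itself as the unreactive bromomagnesium carboxylate; the acetone released takes up a fourth equivalent), followed by acid-induced γ-lactonisation; the stereocentre is the one bought in 1 and no bond to it is made or broken.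

Step 2
Reactants: 4 genistein (5,7-dihydroxy-3-(4-hydroxyphenyl)-4H-chromen-4-one)
Product: 5 5,7-bis(benzyloxy)-3-[4-(benzyloxy)phenyl]-4H-chromen-4-one
Conditions: BnBr (4.5 equiv), K2CO3 (6 equiv), n-Bu4NI (10 mol %), DMF, 70 °C, 16 h
Reagents that add atoms: benzyl bromide, BrCc1ccccc1
Why: Williamson ether synthesis; excess benzyl bromide in hot DMF also alkylates the hydrogen-bonded 5-OH, and full protection is what later directs iodination to C8 and keeps phenoxides away from the photocatalyst.

Step 3
Reactants: 5 5,7-bis(benzyloxy)-3-[4-(benzyloxy)phenyl]-4H-chromen-4-one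
Product: 6 5,7-bis(benzyloxy)-3-[4-(benzyloxy)phenyl]-8-iodo-4H-chromen-4-one
Conditions: NIS (1.05 equiv), TFA (10 mol %), CH2Cl2, 0 °C → rt, dark, 2 h
Reagents that add atoms: N-iodosuccinimide, O=C1CCC(=O)N1I
Why: Electrophilic aromatic iodination; ring A is by far the most electron-rich ring, C8 is ortho/para to both benzyloxy groups and ortho to O1, while C6 is flanked by two benzyloxy groups, as in the standard 8-iodination of 5,7-dialkoxyflavones.

Step 4
Reactants: 3 (4S)-4-hydroxy-5,5-dimethyloxolan-2-one; 6 5,7-bis(benzyloxy)-3-[4-(benzyloxy)phenyl]-8-iodo-4H-chromen-4-one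
Product: 8 5,7-bis(benzyloxy)-3-[4-(benzyloxy)phenyl]-8-[(2S)-2,3-dihydroxy-3-methylbutyl]-4H-chromen-4-one, via cesium (3S)-3,4-dihydroxy-4-methylpentanoate 7 (not isolated)
Conditions: 3 (1.6 equiv), CsOH·H2O (1.5 equiv), DMSO, rt, 30 min; then 6 (1.0 equiv), [Ir(dF(CF3)ppy)2(dtbbpy)]PF6 (2 mol %), NiCl2(dme) (10 mol %), dtbbpy (15 mol %), degassed DMSO–DMA, 450 nm LEDs, 25–30 °C, 24 h (dF(CF3)ppy = cyclometalated 2-(2,4-difluorophenyl)-5-(trifluoromethyl)pyridine; dtbbpy = 4,4'-di-tert-butyl-2,2'-bipyridine; dme = 1,2-dimethoxyethane)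
Reagents that add atoms: cesium hydroxide monohydrate, [Cs+].[OH-].O (supplies the Cs and one carboxylate O of 7; neither remains in 8)
Why: Proposed new method: a decarboxylative ring-opening arylation in which a β-hydroxy-γ-lactone serves as a latent, unprotected 2,3-dihydroxyalkyl radical — hydroxide opens 3 to carboxylate 7, the photoexcited trivalent iridium complex oxidises the carboxylate, loss of CO2 gives the primary radical •CH2–CH(OH)–CMe2OH, zerovalent nickel inserts into the carbon–iodine bond of 6, the divalent arylnickel captures the radical and the trivalent aryl(alkyl)nickel reductively eliminates to form C8–C1'', after which reduced iridium returns monovalent nickel to the zerovalent state; the closest known reaction type is iridium/nickel metallaphotoredox decarboxylative arylation of alkyl carboxylic acids (not shown for a lactone-derived, diol-bearing primary carboxylate or an 8-iodochromone), and nickel-catalysed reductive epoxide–aryl halide couplings show that β-oxygenated alkylnickel species couple faster than they β-eliminate; the stereocentre is β to the radical and is not touched.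

Step 5
Reactants: 8 5,7-bis(benzyloxy)-3-[4-(benzyloxy)phenyl]-8-[(2S)-2,3-dihydroxy-3-methylbutyl]-4H-chromen-4-one
Product: 9 erycibenin B (8-[(2S)-2,3-dihydroxy-3-methylbutyl]-5,7-dihydroxy-3-(4-hydroxyphenyl)-4H-chromen-4-one)
Conditions: H2 (1 atm), 10% Pd/C, EtOAc–MeOH (1:1), rt, 2–3 h, stopped at full conversion (TLC)
Reagents that add atoms: none
Why: Catalytic hydrogenolysis of the three aryl benzyl ethers is faster than hydrogenation of the vinylogous-ester C2=C3 bond and is neutral, so the diol, the pyranone and the stereocentre are untouched.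

**Compound list**
1 | 2-[(4S)-2,2-dimethyl-5-oxo-1,3-dioxolan-4-yl]acetic acid | CC1(C)O[C@@H](CC(=O)O)C(=O)O1 | starting material
2 | (3S)-3,4-dihydroxy-4-methylpentanoic acid | CC(C)(O)[C@@H](O)CC(=O)O | intermediate
3 | (4S)-4-hydroxy-5,5-dimethyloxolan-2-one | CC1(C)OC(=O)C[C@@H]1O | intermediate
4 | genistein | O=c1c(-c2ccc(O)cc2)coc2cc(O)cc(O)c12 | starting material
5 | 5,7-bis(benzyloxy)-3-[4-(benzyloxy)phenyl]-4H-chromen-4-one | O=c1c(-c2ccc(OCc3ccccc3)cc2)coc2cc(OCc3ccccc3)cc(OCc3ccccc3)c12 | intermediate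
6 | 5,7-bis(benzyloxy)-3-[4-(benzyloxy)phenyl]-8-iodo-4H-chromen-4-one | Ic1c(OCc2ccccc2)cc(OCc2ccccc2)c2c(=O)c(-c3ccc(OCc4ccccc4)cc3)coc12 | intermediate
7 | cesium (3S)-3,4-dihydroxy-4-methylpentanoate | CC(C)(O)[C@@H](O)CC(=O)[O-].[Cs+] | intermediate
8 | 5,7-bis(benzyloxy)-3-[4-(benzyloxy)phenyl]-8-[(2S)-2,3-dihydroxy-3-methylbutyl]-4H-chromen-4-one | CC(C)(O)[C@@H](O)Cc1c(OCc2ccccc2)cc(OCc2ccccc2)c2c(=O)c(-c3ccc(OCc4ccccc4)cc3)coc12 | intermediate
9 | erycibenin B | CC(C)(O)[C@@H](O)Cc1c(O)cc(O)c2c(=O)c(-c3ccc(O)cc3)coc12 | target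

**Count**
Total steps: 5. Longest linear sequence: 4 (4 → 5 → 6 → 8 → 9).

**Three steps most likely to fail**

Step 4 (the proposed new coupling). A primary, non-stabilised carboxylate is the hardest class to oxidise. Aryl ester formation, hydrodeiodination back to 5, quenching of the photocatalyst by the iodide that builds up, and radical addition to C2 of the isoflavone may compete. The fallback uses known chemistry, sets out from 3 and 6 and comes back at 8. Lactone 3 is opened and protected in one pot (2,2-dimethoxypropane, MeOH, cat. TsOH·H2O, rt) to methyl 2-[(4S)-2,2,5,5-tetramethyl-1,3-dioxolan-4-yl]acetate F3. This is saponified (LiOH·H2O, THF–H2O, then pH 4) to 2-[(4S)-2,2,5,5-tetramethyl-1,3-dioxolan-4-yl]acetic acid F4 and activated (N-hydroxyphthalimide, N,N'-diisopropylcarbodiimide, cat. DMAP, CH2Cl2) as 1,3-dioxoisoindolin-2-yl 2-[(4S)-2,2,5,5-tetramethyl-1,3-dioxolan-4-yl]acetate F5. F5 is joined to 6 by the established nickel-catalysed reductive decarboxylative coupling of N-(acyloxy)phthalimides with aryl iodides (NiBr2(dme) 10 mol %, dtbbpy, DMA, rt, run electroreductively in an undivided cell with a sacrificial Zn anode, or simply with Zn powder). This gives 5,7-bis(benzyloxy)-3-[4-(benzyloxy)phenyl]-8-{[(4S)-2,2,5,5-tetramethyl-1,3-dioxolan-4-yl]methyl}-4H-chromen-4-one F6. Mild acetonide hydrolysis (cat. TsOH·H2O, MeOH–H2O, 40 °C) then gives 8.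

Step 1 (Grignard addition on the unprotected acid). The bromomagnesium carboxylate may precipitate and stall the reaction, the tetrahedral intermediate may survive to work-up and give the methyl ketone, and the small polar lactone is hard to extract. The fallback sets out from 1 and comes back at 3. The acid is masked (tert-butyl 2,2,2-trichloroacetimidate, cat. BF3·OEt2, CH2Cl2–cyclohexane, rt) as tert-butyl 2-[(4S)-2,2-dimethyl-5-oxo-1,3-dioxolan-4-yl]acetate F1. MeMgBr (3.3 equiv, THF, −40 → 0 °C) adds only to the dioxolanone and gives tert-butyl (3S)-3,4-dihydroxy-4-methylpentanoate F2, which is extractable. Cat. TsOH·H2O in toluene at 50 °C closes it to lactone 3 with loss of tert-butanol.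

Step 5 (global hydrogenolysis). The C2=C3 bond may be partly reduced to the isoflavanone, or the hindered 7-O-benzyl group next to the new side chain may come off slowly. The fallback changes the protecting-group plan, sets out from 4 and comes back at 9. Genistein is protected (MOMCl, NaH, DMF, 0 °C → rt) as 5,7-bis(methoxymethoxy)-3-[4-(methoxymethoxy)phenyl]-4H-chromen-4-one F7 and iodinated at C8 (NIS, DMF, rt, no acid) to 8-iodo-5,7-bis(methoxymethoxy)-3-[4-(methoxymethoxy)phenyl]-4H-chromen-4-one F8. F8 is coupled with carboxylate 7 under the step 4 conditions to 8-[(2S)-2,3-dihydroxy-3-methylbutyl]-5,7-bis(methoxymethoxy)-3-[4-(methoxymethoxy)phenyl]-4H-chromen-4-one F9. All three acetals are removed by mild acid methanolysis (2 N HCl, MeOH, 40 °C) to give 9 with no reductive step.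

**Further compounds**
F1 | step 1 | tert-butyl 2-[(4S)-2,2-dimethyl-5-oxo-1,3-dioxolan-4-yl]acetate | CC1(C)O[C@@H](CC(=O)OC(C)(C)C)C(=O)O1
F2 | step 1 | tert-butyl (3S)-3,4-dihydroxy-4-methylpentanoate | CC(C)(O)[C@@H](O)CC(=O)OC(C)(C)C
F3 | step 4 | methyl 2-[(4S)-2,2,5,5-tetramethyl-1,3-dioxolan-4-yl]acetate | COC(=O)C[C@@H]1OC(C)(C)OC1(C)C
F4 | step 4 | 2-[(4S)-2,2,5,5-tetramethyl-1,3-dioxolan-4-yl]acetic acid | OC(=O)C[C@@H]1OC(C)(C)OC1(C)C
F5 | step 4 | 1,3-dioxoisoindolin-2-yl 2-[(4S)-2,2,5,5-tetramethyl-1,3-dioxolan-4-yl]acetate | O=C(C[C@@H]1OC(C)(C)OC1(C)C)ON1C(=O)c2ccccc2C1=O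
F6 | step 4 | 5,7-bis(benzyloxy)-3-[4-(benzyloxy)phenyl]-8-{[(4S)-2,2,5,5-tetramethyl-1,3-dioxolan-4-yl]methyl}-4H-chromen-4-one | O=c1c(-c2ccc(OCc3ccccc3)cc2)coc2c(C[C@@H]3OC(C)(C)OC3(C)C)c(OCc3ccccc3)cc(OCc3ccccc3)c12
F7 | step 5 | 5,7-bis(methoxymethoxy)-3-[4-(methoxymethoxy)phenyl]-4H-chromen-4-one | O=c1c(-c2ccc(OCOC)cc2)coc2cc(OCOC)cc(OCOC)c12
F8 | step 5 | 8-iodo-5,7-bis(methoxymethoxy)-3-[4-(methoxymethoxy)phenyl]-4H-chromen-4-one | Ic1c(OCOC)cc(OCOC)c2c(=O)c(-c3ccc(OCOC)cc3)coc12
F9 | step 5 | 8-[(2S)-2,3-dihydroxy-3-methylbutyl]-5,7-bis(methoxymethoxy)-3-[4-(methoxymethoxy)phenyl]-4H-chromen-4-one | CC(C)(O)[C@@H](O)Cc1c(OCOC)cc(OCOC)c2c(=O)c(-c3ccc(OCOC)cc3)coc12
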